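**Strategy.** The route rests on cutting ring C of the upper flavan unit at C2–C3 and O1–C8a: O1–C2 is the carbonyl of a 4-oxygenated benzoate, and C3–C4–C4a–C8a is a 2'-fluoroacetophenone. The key step exploits the ortho placement of O1 and C4 on ring A: with C4 as a ketone, C3 is an enolate carbon and C8a an SNAr-active fluoroarene carbon, so one Claisen/SNAr cascade joins ketone 2 and ester 3 into flavone 5. Asymmetric hydrogenation then sets C2, and a stereoconvergent Friedel–Crafts coupling of the C4 cation with benzylated (−)-epiafzelechin forms the C4–C8 bond trans to the 2-aryl group before global hydrogenolysis.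

Key step: step 2

Remark: (−)-epiafzelechin (8), the (2R,3R) flavan-3-ol that forms the lower unit, is taken as a commercially available chiral-pool compound. Flavan numbering (O1, C2, C3, C4, C4a, C8a) is used for both units. The target is the 2,4-trans (2S,4R) flavan linked through C4 to C8 of the lower unit.

**Step 1**
Reactants: 1 1-(2-fluoro-4-hydroxyphenyl)ethan-1-one
Product: 2 1-[4-(benzyloxy)-2-fluorophenyl]ethan-1-one
Conditions: BnBr (1.1 equiv), K2CO3, DMF, rt
Reagents that add atoms: benzyl bromide BrCc1ccccc1
Why: Williamson ether synthesis on the phenoxide, which is far more nucleophilic than the ketone enolate under carbonate conditions, so the acetyl group and the C–F bond should stay untouched.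

**Step 2**
Reactants: 2 1-[4-(benzyloxy)-2-fluorophenyl]ethan-1-one, 3 methyl 4-(benzyloxy)benzoate
Product: 5 7-(benzyloxy)-2-[4-(benzyloxy)phenyl]-4H-chromen-4-one, via potassium diketonate 4 (not isolated)
Conditions: KOtBu (2.5 equiv), THF, 0 °C to rt; then DMSO, 90 °C, same flask
Reagents that add atoms: none
Why: Claisen condensation followed by intramolecular SNAr, an anionic (4+2) annulation: the potassium enolate of 2 attacks the ester carbonyl of 3 and expels methoxide, which forms C2–C3 and, after deprotonation, the chelated diketonate 4; on heating, the enolate oxygen on the former ester carbon adds to the fluorine-bearing ring carbon, which the ortho acyl group activates, and fluoride leaves from the Meisenheimer intermediate, which forms O1–C8a. The closest known reaction type is the base-mediated cyclisation of 1-(2-fluoroaryl)-1,3-diketones to chromones, here run in the same flask as the Claisen step that makes the diketone. Ring C closes by oxygen attack on the sp2 arene carbon, formally a 6-exo-trig addition–elimination. No stereocentre is formed, since the product is the planar flavone whose C2=C3 bond and C4 carbonyl are the handles for the asymmetric hydrogenation of step 3. The step needs C-acylation rather than O-acylation of the enolate, which the excess base secures by draining the equilibrium into the stable diketonate, and ring closure through oxygen rather than carbon, which only the six-membered transition state allows; displacement of fluoride by methoxide or tert-butoxide should stay slow because 2 and 4 are present as electron-rich enolates until the intramolecular step takes over.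

**Step 3**
Reactants: 5 7-(benzyloxy)-2-[4-(benzyloxy)phenyl]-4H-chromen-4-one
Product: 7 (2S,4S)-7-(benzyloxy)-2-[4-(benzyloxy)phenyl]-3,4-dihydro-2H-chromen-4-ol, via flavanone 6 (not isolated)
Conditions: Ru(cod)(2-methylallyl)2 (5 mol %), 1,3-bis[1-(naphthalen-1-yl)ethyl]-4,5-dihydroimidazolium tetrafluoroborate (single antipode, 10 mol %), KOtBu (15 mol %), H2 (100 bar), toluene/tert-amyl alcohol, 40 °C
Reagents that add atoms: none
Why: Ru–NHC-catalysed asymmetric hydrogenation of a flavone, in which the chiral carbene ligands distinguish the enantiotopic faces of C2=C3 and set C2 as S (the ligand antipode that delivers the 2S series is used, both being accessible from 1-(1-naphthyl)ethylamine), after which the carbonyl of 6 should be reduced anti to the 2-aryl group to the 2,4-cis alcohol; benzyl ethers and arene rings should be left alone, and the C4 configuration is of no consequence because C4 is ionised in step 5.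

**Step 4**
Reactants: 8 (−)-epiafzelechin
Product: 9 (2R,3R)-5,7-bis(benzyloxy)-2-[4-(benzyloxy)phenyl]-3,4-dihydro-2H-chromen-3-ol
Conditions: BnBr (3.3 equiv), K2CO3, DMF, 0 °C to rt
Reagents that add atoms: benzyl bromide BrCc1ccccc1
Why: Williamson ether synthesis that is selective for the three phenoxides over the non-acidic secondary C3 alcohol, with both stereocentres untouched at room temperature.

**Step 5**
Reactants: 7 (2S,4S)-7-(benzyloxy)-2-[4-(benzyloxy)phenyl]-3,4-dihydro-2H-chromen-4-ol, 9 (2R,3R)-5,7-bis(benzyloxy)-2-[4-(benzyloxy)phenyl]-3,4-dihydro-2H-chromen-3-ol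
Product: 11 (2R,3R)-5,7-bis(benzyloxy)-8-{(2S,4R)-7-(benzyloxy)-2-[4-(benzyloxy)phenyl]-3,4-dihydro-2H-chromen-4-yl}-2-[4-(benzyloxy)phenyl]-3,4-dihydro-2H-chromen-3-ol, via flavan-4-yl cation 10 (not isolated)
Conditions: 9 (3 equiv), TMSOTf (0.3 equiv), 4 Å molecular sieves, CH2Cl2, −78 to −40 °C
Reagents that add atoms: none
Why: Dehydrative Friedel–Crafts alkylation through an SN1 path, in which ionisation of the benzylic C4 alcohol (the water released being taken up by the sieves) gives cation 10, stabilised by O1 and the C7 ether; C8 of 9, the usual reacting position of 5,7-di-O-benzyl flavan-3-ols, should capture it by axial attack on the face opposite the pseudo-equatorial 2-aryl group, so that either C4 epimer of the alcohol converges on the 2,4-trans (4R) product.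

**Step 6**
Reactants: 11 (2R,3R)-5,7-bis(benzyloxy)-8-{(2S,4R)-7-(benzyloxy)-2-[4-(benzyloxy)phenyl]-3,4-dihydro-2H-chromen-4-yl}-2-[4-(benzyloxy)phenyl]-3,4-dihydro-2H-chromen-3-ol
Product: 12 (2R,3R)-8-[(2S,4R)-7-hydroxy-2-(4-hydroxyphenyl)-3,4-dihydro-2H-chromen-4-yl]-2-(4-hydroxyphenyl)-3,4-dihydro-2H-chromene-3,5,7-triol
Conditions: H2 (1 atm), Pd(OH)2/C, THF/MeOH, rt
Reagents that add atoms: none
Why: Hydrogenolysis of the five aryl benzyl ethers, which under these mild conditions should leave the cyclic C2–O1 ethers, the doubly benzylic C4–C8 bond and all four stereocentres intact.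

**Compound list**

1 | 1-(2-fluoro-4-hydroxyphenyl)ethan-1-one | CC(=O)c1ccc(O)cc1F | starting material
2 | 1-[4-(benzyloxy)-2-fluorophenyl]ethan-1-one | CC(=O)c1ccc(OCc2ccccc2)cc1F | intermediate
3 | methyl 4-(benzyloxy)benzoate | COC(=O)c1ccc(OCc2ccccc2)cc1 | starting material
4 | 1-[4-(benzyloxy)-2-fluorophenyl]-3-[4-(benzyloxy)phenyl]propane-1,3-dione, present in the flask as its potassium enolate | O=C(CC(=O)c1ccc(OCc2ccccc2)cc1)c1ccc(OCc2ccccc2)cc1F | intermediate
5 | 7-(benzyloxy)-2-[4-(benzyloxy)phenyl]-4H-chromen-4-one | O=c1cc(-c2ccc(OCc3ccccc3)cc2)oc2cc(OCc3ccccc3)ccc12 | intermediate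
6 | (2S)-7-(benzyloxy)-2-[4-(benzyloxy)phenyl]-2,3-dihydro-4H-chromen-4-one | c1ccc(COc2ccc([C@@H]3CC(=O)c4ccc(OCc5ccccc5)cc4O3)cc2)cc1 | intermediate
7 | (2S,4S)-7-(benzyloxy)-2-[4-(benzyloxy)phenyl]-3,4-dihydro-2H-chromen-4-ol (2,4-cis) | c1ccc(COc2ccc([C@@H]3C[C@H](O)c4ccc(OCc5ccccc5)cc4O3)cc2)cc1 | intermediate
8 | (−)-epiafzelechin, (2R,3R)-2-(4-hydroxyphenyl)-3,4-dihydro-2H-chromene-3,5,7-triol | c1c(O)cc(O)c2c1O[C@H](c1ccc(O)cc1)[C@H](O)C2 | starting material
9 | (2R,3R)-5,7-bis(benzyloxy)-2-[4-(benzyloxy)phenyl]-3,4-dihydro-2H-chromen-3-ol | c1c(OCc3ccccc3)cc(OCc3ccccc3)c2c1O[C@H](c1ccc(OCc3ccccc3)cc1)[C@H](O)C2 | intermediate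
10 | (2S)-7-(benzyloxy)-2-[4-(benzyloxy)phenyl]-3,4-dihydro-2H-chromen-4-ylium (C4 cation) | c1ccc(COc2ccc([C@@H]3C[CH+]c4ccc(OCc5ccccc5)cc4O3)cc2)cc1 | intermediate
11 | (2R,3R)-5,7-bis(benzyloxy)-8-{(2S,4R)-7-(benzyloxy)-2-[4-(benzyloxy)phenyl]-3,4-dihydro-2H-chromen-4-yl}-2-[4-(benzyloxy)phenyl]-3,4-dihydro-2H-chromen-3-ol | c1ccc(COc2ccc([C@@H]3C[C@@H](c4c(OCc5ccccc5)cc(OCc5ccccc5)c5c4O[C@H](c4ccc(OCc6ccccc6)cc4)[C@H](O)C5)c4ccc(OCc6ccccc6)cc4O3)cc2)cc1 | intermediate
12 | (2R,3R)-8-[(2S,4R)-7-hydroxy-2-(4-hydroxyphenyl)-3,4-dihydro-2H-chromen-4-yl]-2-(4-hydroxyphenyl)-3,4-dihydro-2H-chromene-3,5,7-triol | Oc1ccc([C@@H]2C[C@@H](c3c(O)cc(O)c4c3O[C@H](c3ccc(O)cc3)[C@H](O)C4)c3ccc(O)cc3O2)cc1 | target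

**Totals.** Total step count: 6. Longest linear sequence: 5 steps (steps 1, 2, 3, 5, 6); step 4 is a one-step side branch.

**Steps most likely to fail**

Step 5. The nucleophile may attack both faces of the cation, giving the 2,4-cis isomer beside the wanted trans one. It may also react through C6 instead of C8. Alcohol 7 may alkylate itself through its own electron-rich ring A, and the acid may open the benzylic C2–O1 ether with loss of the C2 configuration. The fallback sets out from 7 and replaces ionisation of the alcohol by thiophilic activation. Thiolysis of 7 with benzyl mercaptan (ZnI2 cat., CH2Cl2, 0 °C) should give (2S)-7-(benzyloxy)-2-[4-(benzyloxy)phenyl]-4-(benzylsulfanyl)-3,4-dihydro-2H-chromene F1 as a mixture of C4 epimers. AgBF4 in THF/CH2Cl2 at −40 to 0 °C, with 9 in excess, then releases the same cation slowly and without a strong Brønsted acid at the outset, which should curb self-alkylation and ring opening. The fallback comes back to the route at 11.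

Step 3. Facial discrimination at C2=C3 may be insufficient, the reduction may stall at the ketone stage, or benzyl ethers may be lost under the high hydrogen pressure. The fallback sets out from 2 and moves the creation of the C2 stereocentre to a conjugate addition. The same Claisen/SNAr cascade with ethyl formate (KOtBu, THF, then DMSO, 90 °C) should pass through 3-[4-(benzyloxy)-2-fluorophenyl]-3-oxopropanal F2 (as its enolate, not isolated) to 7-(benzyloxy)-4H-chromen-4-one F3. Asymmetric conjugate addition of 4-(benzyloxy)phenylboronic acid with Pd(OCOCF3)2, a single antipode of 4-tert-butyl-2-(pyridin-2-yl)-4,5-dihydrooxazole (the one that gives the 2S ketone), NH4PF6 and water in 1,2-dichloroethane at 60 °C should give flavanone 6, now isolated. NaBH4 in MeOH/THF at 0 °C should then reduce 6 from the face opposite the 2-aryl group to the 2,4-cis alcohol, so the fallback comes back to the route at 7.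

Step 2. The ring closure may stall at the diketonate stage because the anionic enolate deactivates the fluoroarene, fluoride may be displaced by methoxide or tert-butoxide, or retro-Claisen cleavage may set in on heating. The fallback sets out from ester 3 and closes the O1–C8a bond by copper catalysis instead of SNAr. Commercial 1-(2-bromo-4-hydroxyphenyl)ethan-1-one is benzylated as in step 1 (BnBr, K2CO3, DMF, rt) to 1-[4-(benzyloxy)-2-bromophenyl]ethan-1-one F4. Claisen condensation of F4 with 3 (KOtBu, THF) should give 1-[4-(benzyloxy)-2-bromophenyl]-3-[4-(benzyloxy)phenyl]propane-1,3-dione F5 as its enolate. Addition of CuI (10 mol %), 1,10-phenanthroline and DMF to the same flask and heating to 100 °C should effect an Ullmann-type intramolecular O-arylation. The fallback comes back to the route at 5.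

**Further compounds**

F1 | step 5 | (2S)-7-(benzyloxy)-2-[4-(benzyloxy)phenyl]-4-(benzylsulfanyl)-3,4-dihydro-2H-chromene (C4 epimers) | c1ccc(COc2ccc([C@@H]3CC(SCc4ccccc4)c4ccc(OCc5ccccc5)cc4O3)cc2)cc1
F2 | step 3 | 3-[4-(benzyloxy)-2-fluorophenyl]-3-oxopropanal | O=CCC(=O)c1ccc(OCc2ccccc2)cc1F
F3 | step 3 | 7-(benzyloxy)-4H-chromen-4-one | O=c1ccoc2cc(OCc3ccccc3)ccc12
F4 | step 2 | 1-[4-(benzyloxy)-2-bromophenyl]ethan-1-one | CC(=O)c1ccc(OCc2ccccc2)cc1Br
F5 | step 2 | 1-[4-(benzyloxy)-2-bromophenyl]-3-[4-(benzyloxy)phenyl]propane-1,3-dione | O=C(CC(=O)c1ccc(OCc2ccccc2)cc1)c1ccc(OCc2ccccc2)cc1Br
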